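All runs are simulated for an exercise, noise included.

30.0 % is the number to hold this flask against. Call it F, the partner charged over the two substrates charged together: if each product molecule takes up one partner, conversion of the racemate stops near F, whichever hand reacts.

| flask | left-handed substrate | right-handed substrate | partner | free catalyst | remark | time |
|---|---|---|---|---|---|---|
| midnight | 1 M | 1 M | 0.60 equiv | 1 mol% | run made earlier |  |
| dawn | 1 M | 1 M | 0.60 equiv | 1.5 mol% | run made earlier |  |
| noon | 1 M | 1 M | 0.90 equiv | 2 mol% | run made earlier |  |
| flask | 1.0 M | 1.0 M | 0.600 equiv | 2 mol% |  | 2.5 d |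

| run | time / d | left-handed product / % | right-handed product / % |
|---|---|---|---|
| midnight | 0.208 | 3 | 5 |
| midnight | 0.417 | 7 | 8 |
| midnight | 0.625 | 9 | 7 |
| midnight | 1.25 | 12 | 11 |
| midnight | 2.50 | 14 | 14 |
| dawn | 0.500 | 10 | 9 |
| dawn | 1.04 | 11 | 14 |
| dawn | 1.67 | 15 | 15 |
| dawn | 2.08 | 14 | 14 |
| dawn | 2.50 | 13 | 14 |
| noon | 0.208 | 7 | 11 |
| noon | 0.625 | 14 | 18 |
| noon | 1.25 | 22 | 20 |
| noon | 1.67 | 24 | 23 |
| noon | 2.50 | 21 | 22 |

(readings scatter by 1.5 percentage points)

- free catalyst is single-handed; left-handed substrate and right-handed substrate are mirror images of each other, charged as a racemate, each of them at the stated concentration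
- an excess is the difference of the two amounts in percent of their sum
- an excess is below zero if the other one leads

1. excess of left-handed product over right-handed product in the product at 6.0 h
2. excess of left-handed product over right-handed product in the product at 2.5 d
3. part of the left-handed substrate and right-handed substrate charged together that has reacted at 2.5 d

Test F on the earlier runs, where a sum of two readings carries about 2.1 percentage points. The midnight run has F = 30.0 % and its last two readings sum to 28.0 % of product; the dawn run, with more catalyst and the same F, reads 27.0 % at its last point. The noon run has F = 45.0 % and reads 43.0 % at its last point. So the height follows F in these runs, though the noon run differs in catalyst as well as in partner. F says nothing of the hand: the first midnight reading is 3 % left-handed against 5 % right-handed, the last 14 % against 14 %.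

My reckoning for conversion is therefore 30.0 %. The forecast says slightly less, 29 % (range 27 % to 30.5 %), with excesses of −8 % at 6.0 h and 0 % at 2.5 d, and it remarks: “The early preference therefore seems to fade”.

The flask gives excesses of −6.24 % at 6.0 h and −0.0177 % at 2.5 d, and a conversion of 30.2 %, each within the forecast's range.

    free catalyst + left-handed substrate ⇌ catalyst intermediate A (K = 0.210 M⁻¹, k = 3.40 M⁻¹ min⁻¹)
    free catalyst + right-handed substrate ⇌ catalyst intermediate B (K = 1.10 M⁻¹, k = 0.820 M⁻¹ min⁻¹)
    partner + catalyst intermediate A → free catalyst + left-handed product (k = 0.600 M⁻¹ min⁻¹)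
    partner + catalyst intermediate B → free catalyst + right-handed product (k = 0.200 M⁻¹ min⁻¹)
    2 free catalyst ⇌ resting dimer, settled at all times (K = 28.0 M⁻¹)
    left-handed product ⇌ right-handed product (k = 0.00360 min⁻¹)
    free catalyst ⇌ dormant form (K = 0.920, k = 0.0270 min⁻¹)

In this flask the partner is the limiting reagent: 0.36 % of its charge remained at 2.50 d, less than the 64 % of its own charge left to the right-handed substrate. This flask's conversion stands 0.20 points from F. For the neighbour charged with 0.360 equiv of partner, F gives 18.0 %; the computed conversion there is 18.3 %.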